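The route rests on disconnecting the O1–C2 ether bond of ring C, which reveals a 2'-hydroxychalcone. The key step copies the chalcone isomerase reaction: a cinchona-thiourea-catalysed 6-endo-trig oxa-Michael addition of the ring A phenol oxygen O1 onto C2 of the C2=C3–C4=O enone closes ring C and sets the C2 stereocentre in one operation. Its precursor carries the geranyl group already at the future C6 and has the oxygen next to it (future O5) capped as a MOM ether, so only O1 can cyclise and the 6-geranyl (not 8-geranyl) flavanone must result. Ring A is assembled regiospecifically by directed metalation, C–H borylation/oxidation and an aryllithium–Weinreb amide coupling.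

Key step: step 7

Assumption: the quinidine-derived thiourea is taken to favour attack on the enone face that gives (2S); if the sense proves opposite, the quinine-derived pseudo-enantiomer is used under the same conditions.

Step 1
Reactants: 1 1,3-bis(methoxymethoxy)benzene; 2 geranyl bromide [(2E)-1-bromo-3,7-dimethylocta-2,6-diene]
Product: 4 2-[(2E)-3,7-dimethylocta-2,6-dien-1-yl]-1,3-bis(methoxymethoxy)benzene, via 2,6-bis(methoxymethoxy)phenyllithium 3 (not isolated)
Conditions: n-BuLi (1.1 equiv), THF, 0 °C to rt; CuBr·SMe2 (10 mol%), then 2, −78 °C to rt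
Reagents that add atoms: none
Why: Directed ortho-metalation removes the proton flanked by both OMOM groups, and copper-catalysed allylic substitution of the aryllithium on the primary allylic bromide (SN2 mode) should give the linear (E)-geranyl arene.

Step 2
Reactants: 4 2-[(2E)-3,7-dimethylocta-2,6-dien-1-yl]-1,3-bis(methoxymethoxy)benzene
Product: 6 4-[(2E)-3,7-dimethylocta-2,6-dien-1-yl]-3,5-bis(methoxymethoxy)phenol, via aryl pinacol boronate 5 (not isolated)
Conditions: [Ir(OMe)(cod)]2 (1.5 mol%), 4,4'-di-tert-butyl-2,2'-bipyridine (3 mol%), B2pin2 (1.0 equiv), THF, 60 °C; then aq NaOH, 30% H2O2, 0 °C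
Reagents that add atoms: hydrogen peroxide, OO
Why: Sterically controlled iridium-catalysed aromatic C–H borylation should select the only ring C–H without an ortho substituent (para to the geranyl group), and oxidation of the C–B bond then gives the phenol whose oxygen becomes O1.

Step 3
Reactants: 6 4-[(2E)-3,7-dimethylocta-2,6-dien-1-yl]-3,5-bis(methoxymethoxy)phenol
Product: 7 2-bromo-4-[(2E)-3,7-dimethylocta-2,6-dien-1-yl]-3,5-bis(methoxymethoxy)phenol
Conditions: NBS (1.0 equiv), CH2Cl2, −78 °C
Reagents that add atoms: N-bromosuccinimide, O=C1CCC(=O)N1Br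
Why: Electrophilic aromatic bromination of the strongly activated phenol, whose para position is blocked and whose two ortho positions are equivalent, should give a single regioisomer faster than the alkenes react at low temperature.

Step 4
Reactants: 8 3,5-dihydroxybenzaldehyde
Product: 9 3,5-bis(methoxymethoxy)benzaldehyde
Conditions: MOMCl (2.5 equiv), DIPEA, CH2Cl2, 0 °C to rt
Reagents that add atoms: chloromethyl methyl ether, COCCl
Why: Base-mediated O-alkylation of both phenols with the α-chloro ether (Williamson-type MOM protection) is routine for this aldehyde.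

Step 5
Reactants: 9 3,5-bis(methoxymethoxy)benzaldehyde; 10 diethyl [2-(methoxy(methyl)amino)-2-oxoethyl]phosphonate
Product: 11 (2E)-3-[3,5-bis(methoxymethoxy)phenyl]-N-methoxy-N-methylprop-2-enamide
Conditions: NaH, THF, 0 °C to rt
Reagents that add atoms: none
Why: Horner–Wadsworth–Emmons olefination with a stabilised phosphonate should give the (E)-unsaturated Weinreb amide.

Step 6
Reactants: 7 2-bromo-4-[(2E)-3,7-dimethylocta-2,6-dien-1-yl]-3,5-bis(methoxymethoxy)phenol; 11 (2E)-3-[3,5-bis(methoxymethoxy)phenyl]-N-methoxy-N-methylprop-2-enamide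
Product: 13 (2E)-1-{3-[(2E)-3,7-dimethylocta-2,6-dien-1-yl]-6-hydroxy-2,4-bis(methoxymethoxy)phenyl}-3-[3,5-bis(methoxymethoxy)phenyl]prop-2-en-1-one, via lithium 2-lithiophenoxide dianion 12 (not isolated)
Conditions: t-BuLi (3.0 equiv), THF, −78 °C; then 11, −78 to 0 °C; aq NH4Cl
Reagents that add atoms: none
Why: Phenol deprotonation and bromine–lithium exchange give an aryllithium that adds 1,2 to the Weinreb amide (Weinreb ketone synthesis), the chelated tetrahedral adduct releasing the 2'-hydroxychalcone only on work-up.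

Step 7
Reactants: 13 (2E)-1-{3-[(2E)-3,7-dimethylocta-2,6-dien-1-yl]-6-hydroxy-2,4-bis(methoxymethoxy)phenyl}-3-[3,5-bis(methoxymethoxy)phenyl]prop-2-en-1-one
Product: 14 (2S)-6-[(2E)-3,7-dimethylocta-2,6-dien-1-yl]-5,7-bis(methoxymethoxy)-2-[3,5-bis(methoxymethoxy)phenyl]-2,3-dihydro-4H-chromen-4-one
Conditions: thiourea from 9-amino-9-deoxy-epi-quinidine and 3,5-bis(trifluoromethyl)phenyl isothiocyanate (15 mol%), toluene, rt; filtration through silica
Reagents that add atoms: none
Why: The quinuclidine nitrogen of the catalyst takes up the proton of the chelated 6'-OH while the thiourea hydrogen-bonds the enone carbonyl, and the ion-paired phenoxide O1 adds to the β-carbon (future C2) before the enol tautomerises to the ketone. The closest known reaction type is the cinchona-alkaloid or cinchona-thiourea catalysed enantioselective intramolecular oxa-Michael cyclisation of 2'-hydroxychalcones to flavanones, the laboratory counterpart of chalcone isomerase. Ring C closes in the 6-endo-trig mode. The new C2 stereocentre is set by the catalyst, which shields one face of the enone in the bound ion pair, the quinidine-derived pseudo-enantiomer being chosen for (2S). Regioselectivity is secured by the substrate, because the only free phenol is O1 and the oxygen beside the geranyl group is a MOM ether, so no 8-geranyl isomer can form. The step needs kinetic control, which should hold because the 5-alkoxyflavanone is favoured at equilibrium and the base-free medium and early removal of the catalyst limit retro-Michael erosion of the enantiomeric purity.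

Step 8
Reactants: 14 (2S)-6-[(2E)-3,7-dimethylocta-2,6-dien-1-yl]-5,7-bis(methoxymethoxy)-2-[3,5-bis(methoxymethoxy)phenyl]-2,3-dihydro-4H-chromen-4-one
Product: 15 schizolaenone C
Conditions: aq HCl (3 mol/L), MeOH, 45 °C
Reagents that add atoms: none
Why: Acid-catalysed methanolysis of the four MOM acetals should free the phenols, while the flavanone, which racemises through base-mediated ring opening, keeps its C2 configuration and the geranyl chain tolerates brief dilute acid.

Compound list
1 | 1,3-bis(methoxymethoxy)benzene | COCOc1cccc(OCOC)c1 | starting material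
2 | geranyl bromide, (2E)-1-bromo-3,7-dimethylocta-2,6-diene | CC(C)=CCC/C(C)=C/CBr | starting material
3 | 2,6-bis(methoxymethoxy)phenyllithium | COCOc1cccc(OCOC)c1[Li] | intermediate
4 | 2-[(2E)-3,7-dimethylocta-2,6-dien-1-yl]-1,3-bis(methoxymethoxy)benzene | CC(C)=CCC/C(C)=C/Cc1c(OCOC)cccc1OCOC | intermediate
5 | 2-{4-[(2E)-3,7-dimethylocta-2,6-dien-1-yl]-3,5-bis(methoxymethoxy)phenyl}-4,4,5,5-tetramethyl-1,3,2-dioxaborolane | CC(C)=CCC/C(C)=C/Cc1c(OCOC)cc(B2OC(C)(C)C(C)(C)O2)cc1OCOC | intermediate
6 | 4-[(2E)-3,7-dimethylocta-2,6-dien-1-yl]-3,5-bis(methoxymethoxy)phenol | CC(C)=CCC/C(C)=C/Cc1c(OCOC)cc(O)cc1OCOC | intermediate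
7 | 2-bromo-4-[(2E)-3,7-dimethylocta-2,6-dien-1-yl]-3,5-bis(methoxymethoxy)phenol | CC(C)=CCC/C(C)=C/Cc1c(OCOC)cc(O)c(Br)c1OCOC | intermediate
8 | 3,5-dihydroxybenzaldehyde | O=Cc1cc(O)cc(O)c1 | starting material
9 | 3,5-bis(methoxymethoxy)benzaldehyde | COCOc1cc(C=O)cc(OCOC)c1 | intermediate
10 | diethyl [2-(methoxy(methyl)amino)-2-oxoethyl]phosphonate | CCOP(=O)(OCC)CC(=O)N(C)OC | starting material
11 | (2E)-3-[3,5-bis(methoxymethoxy)phenyl]-N-methoxy-N-methylprop-2-enamide | CON(C)C(=O)/C=C/c1cc(OCOC)cc(OCOC)c1 | intermediate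
12 | lithium 3-[(2E)-3,7-dimethylocta-2,6-dien-1-yl]-6-lithio-2,4-bis(methoxymethoxy)... phenoxide, i.e. the O,C-dilithiated form of 7 (lithium on oxygen and on the former C–Br carbon) | CC(C)=CCC/C(C)=C/Cc1c(OCOC)cc(O[Li])c([Li])c1OCOC | intermediate
13 | (2E)-1-{3-[(2E)-3,7-dimethylocta-2,6-dien-1-yl]-6-hydroxy-2,4-bis(methoxymethoxy)phenyl}-3-[3,5-bis(methoxymethoxy)phenyl]prop-2-en-1-one | CC(C)=CCC/C(C)=C/Cc1c(OCOC)cc(O)c(C(=O)/C=C/c2cc(OCOC)cc(OCOC)c2)c1OCOC | intermediate
14 | (2S)-6-[(2E)-3,7-dimethylocta-2,6-dien-1-yl]-5,7-bis(methoxymethoxy)-2-[3,5-bis(methoxymethoxy)phenyl]-2,3-dihydro-4H-chromen-4-one | CC(C)=CCC/C(C)=C/Cc1c(OCOC)cc2c(c1OCOC)C(=O)C[C@@H](c1cc(OCOC)cc(OCOC)c1)O2 | intermediate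
15 | schizolaenone C, (2S)-2-(3,5-dihydroxyphenyl)-6-[(2E)-3,7-dimethylocta-2,6-dien-1-yl]-5,7-dihydroxy-2,3-dihydro-4H-chromen-4-one | CC(C)=CCC/C(C)=C/Cc1c(O)cc2c(c1O)C(=O)C[C@@H](c1cc(O)cc(O)c1)O2 | target

Total step count: 8. Longest linear sequence: 6 steps (steps 1, 2, 3, 6, 7, 8).

Steps most likely to fail

1. Step 7 (key step). What may go wrong: weak facial discrimination for a chalcone that offers the catalyst only one carbonyl to bind, and erosion of the enantiomeric purity by reversible retro-oxa-Michael opening during a slow cyclisation. Fallback (stereospecific ring closure of the same bond in place of enantiofacial addition): setting out from chalcone 13, copper-catalysed enantioselective conjugate borylation (CuCl, NaOtBu, the Josiphos enantiomer that gives the 3R product, B2pin2, MeOH, THF, rt) should give the (3R)-β-boryl ketone F1. Oxidation with NaBO3·4H2O (THF/H2O), with retention, should give the (3R)-β-hydroxy ketone F2. Mitsunobu cyclisation (PPh3, DIAD, THF, 0 °C) then joins O1 to C2 by SN2 displacement with inversion and comes back to the route at 14.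

2. Step 2. What may go wrong: competing borylation or hydroboration at the trisubstituted alkenes of the geranyl chain, or catalyst inhibition, so that the aromatic C–H borylation stalls. Fallback (oxygen introduced before the alkene-bearing chain): setting out from 1, the same iridium-catalysed borylation on the alkene-free arene should give the aryl pinacol boronate F3, and NaOH/H2O2 should give 3,5-bis(methoxymethoxy)phenol F4. Silylation (TIPSCl, imidazole, DMF) gives the triisopropylsilyl ether F5, in which the bulky, non-coordinating silyloxy group leaves the carbon between the two OMOM groups as the only site of directed ortho-metalation. Treatment with n-BuLi/TMEDA, then CuBr·SMe2 (10 mol%) and geranyl bromide 2, gives the geranylated silyl ether F6. TBAF (THF) removes the silyl group and comes back at phenol 6.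

3. Step 6. What may go wrong: conjugate (1,4) addition of the hindered aryllithium to the unsaturated Weinreb amide, or proton transfer that quenches the dianion, lowering the chalcone yield. Fallback (enone built by aldol condensation in place of acyl substitution with the unsaturated amide): setting out from bromophenol 7, dianion 12 is acylated with N-methoxy-N-methylacetamide to give the methyl ketone F7. Claisen–Schmidt condensation of F7 with aldehyde 9 (KOH, EtOH, rt) comes back at chalcone 13.

Further compounds
F1 | step 7 | (3R)-1-{3-[(2E)-3,7-dimethylocta-2,6-dien-1-yl]-6-hydroxy-2,4-bis(methoxymethoxy)phenyl}-3-[3,5-bis(methoxymethoxy)phenyl]-3-(4,4,5,5-tetramethyl-1,3,2-dioxaborolan-2-yl)propan-1-one | CC(C)=CCC/C(C)=C/Cc1c(OCOC)cc(O)c(C(=O)C[C@@H](B2OC(C)(C)C(C)(C)O2)c2cc(OCOC)cc(OCOC)c2)c1OCOC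
F2 | step 7 | (3R)-1-{3-[(2E)-3,7-dimethylocta-2,6-dien-1-yl]-6-hydroxy-2,4-bis(methoxymethoxy)phenyl}-3-hydroxy-3-[3,5-bis(methoxymethoxy)phenyl]propan-1-one | CC(C)=CCC/C(C)=C/Cc1c(OCOC)cc(O)c(C(=O)C[C@@H](O)c2cc(OCOC)cc(OCOC)c2)c1OCOC
F3 | step 2 | 2-[3,5-bis(methoxymethoxy)phenyl]-4,4,5,5-tetramethyl-1,3,2-dioxaborolane | COCOc1cc(B2OC(C)(C)C(C)(C)O2)cc(OCOC)c1
F4 | step 2 | 3,5-bis(methoxymethoxy)phenol | COCOc1cc(O)cc(OCOC)c1
F5 | step 2 | [3,5-bis(methoxymethoxy)phenoxy]tri(propan-2-yl)silane | COCOc1cc(O[Si](C(C)C)(C(C)C)C(C)C)cc(OCOC)c1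
F6 | step 2 | {4-[(2E)-3,7-dimethylocta-2,6-dien-1-yl]-3,5-bis(methoxymethoxy)phenoxy}tri(propan-2-yl)silane | CC(C)=CCC/C(C)=C/Cc1c(OCOC)cc(O[Si](C(C)C)(C(C)C)C(C)C)cc1OCOC
F7 | step 6 | 1-{3-[(2E)-3,7-dimethylocta-2,6-dien-1-yl]-6-hydroxy-2,4-bis(methoxymethoxy)phenyl}ethan-1-one | CC(C)=CCC/C(C)=C/Cc1c(OCOC)cc(O)c(C(C)=O)c1OCOC
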